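**Retrosynthetic overview**

- Numbering as in the target: ring A = C1–C5 and C10, ring B = C5–C10; α is the face that carries the C4 and C5 methyl groups. The strategy rests on the unit C4(H)(Me)–C5(Me)–C6 of ring A: C4 and C5 are the two alkene carbons of (E)-2-methylbut-2-enal and C6 is its formyl carbon.
- Ring A is formed first, by a catalytic enantioselective Diels–Alder reaction of tiglic aldehyde with a 2-silyloxy-1,3-diene that carries the masked acetonyl chain (C9, C8, C7); it forms C3–C4 and C5–C10.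
- C2 and C3 are set on the monocyclic C1=C10 enone: hydroxylation at C3 (anti to the methyls), inversion to 3α, then hydroxyl-directed reduction of C2 to the 2β,3α-diol.
- Ring B is formed second, by aldol condensation of C7 onto the C6 aldehyde; the C1=C10 alkene then moves to C9=C10.
- Last come the O3 ester (acid from (S)-2-methylbutan-1-ol by oxidation, Horner–Wadsworth–Emmons olefination and saponification) and the C7 hydroxyl (C6=C7 epoxide opened to the diosphenol).

Key step: step 4

Remark: the (R)-hand of the catalyst in step 4 is assigned from the usual pre-transition-state model for α-substituted enals; if the sense found were the opposite, the mirror-image catalyst from natural proline is used with no other change.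

**Route**

Step 1
Reactants: 1 ethyl 2-(2-methyl-1,3-dioxolan-2-yl)acetate
Product: 2 2-(2-methyl-1,3-dioxolan-2-yl)acetaldehyde
Conditions: iBu2AlH (1.05 equiv), CH2Cl2, −78 °C; aq KNaC4H4O6 work-up
Reagents that add atoms: none
Why: Partial ester reduction with iBu2AlH at −78 °C stops at the aluminium hemiacetal, which is stabilised by chelation to a ketal oxygen and releases the aldehyde only on work-up.

Step 2
Reactants: 2 2-(2-methyl-1,3-dioxolan-2-yl)acetaldehyde; 3 1-(triphenylphosphoranylidene)propan-2-one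
Product: 4 (3E)-5-(2-methyl-1,3-dioxolan-2-yl)pent-3-en-2-one
Conditions: CH2Cl2, rt
Reagents that add atoms: none
Why: Wittig olefination with a stabilised, non-basic ylide should give the (E)-enone and does not eliminate the β-ketal.

Step 3
Reactants: 4 (3E)-5-(2-methyl-1,3-dioxolan-2-yl)pent-3-en-2-one
Product: 6 tert-butyldimethyl{[(3E)-5-(2-methyl-1,3-dioxolan-2-yl)penta-1,3-dien-2-yl]oxy}silane, via lithium dienolate 5 (not isolated)
Conditions: LiN(iPr)2 (1.1 equiv), THF, −78 °C; then TBSCl, DMPU, −78 → 0 °C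
Reagents that add atoms: tert-butyldimethylsilyl chloride, CC(C)(C)[Si](C)(C)Cl
Why: Kinetic deprotonation at the α′ methyl group (not at the hindered γ-CH2) and O-silylation of the cross-conjugated lithium enolate give the 2-silyloxy-1,3-diene, leaving the E alkene untouched.

Step 4
Reactants: 6 tert-butyldimethyl{[(3E)-5-(2-methyl-1,3-dioxolan-2-yl)penta-1,3-dien-2-yl]oxy}silane; 7 (2E)-2-methylbut-2-enal (tiglic aldehyde)
Product: 8 (1R,2S,6S)-4-[(tert-butyldimethylsilyl)oxy]-1,6-dimethyl-2-[(2-methyl-1,3-dioxolan-2-yl)methyl]cyclohex-3-ene-1-carbaldehyde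
Conditions: (R)-1-(2-methylphenyl)-3,3-diphenyltetrahydro-1H,3H-pyrrolo[1,2-c][1,3,2]oxazaborole (20 mol%) protonated with (CF3SO2)2NH (20 mol%), 7 (2 equiv), CH2Cl2, −78 → −40 °C; Et3N quench
Reagents that add atoms: none
Why: The N-protonated oxazaborolidine binds the formyl oxygen of 7 (formyl C–H to ring-oxygen contact, s-trans enal lying over a catalyst phenyl group), and the activated enal undergoes a concerted, asynchronous, suprafacial [4+2] cycloaddition with the s-cis diene 6, the known class of oxazaborolidinium-catalysed Diels–Alder reactions of α-substituted enals (tiglic aldehyde included) with 2-silyloxydienes. Ring A closes as a six-membered carbocycle by intermolecular [4+2] union of the diene carbons C3, C2, C1, C10 with the alkene carbons C4 and C5 of 7, forming C3–C4 and C5–C10. The cis relationship of the C4 and C5 methyl groups follows from the E geometry of 7 and suprafacial addition, and the absolute configuration of both centres is set by the catalyst, whose phenyl group screens one face of the bound enal so that the diene adds to the other. C10 is set by the endo or exo mode (drawn for formyl-endo) and need not be controlled, because step 5 makes C10 sp2. The selectivity that is needed is regiochemical, and it is secured by the diene: its 2-silyloxy group and its C10 alkyl group both place the largest HOMO coefficient on the CH2 terminus (C3), which bonds to the β-carbon C4 of the enal. The silyl enol ether and the ketal should survive the low temperature, the catalytic acid loading and the amine quench.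

Step 5
Reactants: 8 (1R,2S,6S)-4-[(tert-butyldimethylsilyl)oxy]-1,6-dimethyl-2-[(2-methyl-1,3-dioxolan-2-yl)methyl]cyclohex-3-ene-1-carbaldehyde
Product: 9 (1R,6S)-1,6-dimethyl-2-[(2-methyl-1,3-dioxolan-2-yl)methyl]-4-oxocyclohex-2-ene-1-carbaldehyde
Conditions: Pd(OAc)2 (1.05 equiv), MeCN, 40 °C
Reagents that add atoms: none
Why: Saegusa–Ito oxidation, in which divalent palladium adds to C1 of the silyl enol ether and syn β-hydride elimination of the only β-hydrogen (C10–H) releases zerovalent palladium, should give the C1=C10 enone and erases the C10 stereocentre, so both cycloadduct epimers converge.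

Step 6
Reactants: 9 (1R,6S)-1,6-dimethyl-2-[(2-methyl-1,3-dioxolan-2-yl)methyl]-4-oxocyclohex-2-ene-1-carbaldehyde
Product: 10 (4R,5S)-4-(dimethoxymethyl)-4,5-dimethyl-3-[(2-methyl-1,3-dioxolan-2-yl)methyl]cyclohex-2-en-1-one
Conditions: MeOSiMe3 (3 equiv), Me3SiOTf (5 mol%), CH2Cl2, −78 °C; pyridine quench
Reagents that add atoms: methoxytrimethylsilane, CO[Si](C)(C)C
Why: Silyl triflate-catalysed acetalisation with an alkoxysilane at −78 °C is selective for the aldehyde over the conjugated ketone and leaves the dioxolane intact, and the acetal keeps C6 out of the enolate and hydride chemistry of steps 7 to 9.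

Step 7
Reactants: 10 (4R,5S)-4-(dimethoxymethyl)-4,5-dimethyl-3-[(2-methyl-1,3-dioxolan-2-yl)methyl]cyclohex-2-en-1-one
Product: 12 (4R,5R,6S)-4-(dimethoxymethyl)-6-hydroxy-4,5-dimethyl-3-[(2-methyl-1,3-dioxolan-2-yl)methyl]cyclohex-2-en-1-one (3β-hydroxyl, trans to the C4 methyl), via sodium dienolate 11 (not isolated)
Conditions: NaN(SiMe3)2 (1.2 equiv), THF, −78 °C; then 2-(phenylsulfonyl)-3-phenyloxaziridine (1.5 equiv), −78 °C; AcOH quench
Reagents that add atoms: 2-(phenylsulfonyl)-3-phenyloxaziridine, O=S(=O)(N1OC1c1ccccc1)c1ccccc1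
Why: Kinetic α′-deprotonation at C3 (C1 is blocked by the alkene) and electrophilic hydroxylation of the enolate by the N-sulfonyloxaziridine should place the hydroxyl on the β face, anti to the C4 and C5 methyl groups, and any 3α epimer formed is itself compound 14.

Step 8
Reactants: 12 (4R,5R,6S)-4-(dimethoxymethyl)-6-hydroxy-4,5-dimethyl-3-[(2-methyl-1,3-dioxolan-2-yl)methyl]cyclohex-2-en-1-one
Product: 14 (4R,5R,6R)-4-(dimethoxymethyl)-6-hydroxy-4,5-dimethyl-3-[(2-methyl-1,3-dioxolan-2-yl)methyl]cyclohex-2-en-1-one (3α-hydroxyl, cis to the C4 methyl), via chloroacetate 13 (not isolated)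
Conditions: PPh3 (2.5 equiv), DIAD (2.5 equiv), ClCH2CO2H (2.5 equiv), toluene, 0 °C → rt; then MeOH, aq NaHCO3, rt
Reagents that add atoms: chloroacetic acid, OC(=O)CCl
Why: Mitsunobu reaction, in which SN2 displacement of the oxyphosphonium of the α-ketol by chloroacetate (accelerated by the adjacent carbonyl) inverts C3 to the α configuration, after which the activated chloroacetate is cleaved by mild methanolysis without enolising the α-ketol.

Step 9
Reactants: 14 (4R,5R,6R)-4-(dimethoxymethyl)-6-hydroxy-4,5-dimethyl-3-[(2-methyl-1,3-dioxolan-2-yl)methyl]cyclohex-2-en-1-one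
Product: 15 (1R,2R,5R,6R)-5-(dimethoxymethyl)-5,6-dimethyl-4-[(2-methyl-1,3-dioxolan-2-yl)methyl]cyclohex-3-ene-1,2-diol (2β,3α-diol)
Conditions: Me4NBH(OAc)3 (4 equiv), MeCN/AcOH (1:1), −30 → 0 °C
Reagents that add atoms: none
Why: Hydroxyl-directed (Evans–Saksena) reduction, in which the C3 hydroxyl displaces acetate on boron and delivers hydride intramolecularly to the same face of the C2 carbonyl, should give the trans 2β,3α-diol and so sets C2, while acetal and ketal are inert.

Step 10
Reactants: 15 (1R,2R,5R,6R)-5-(dimethoxymethyl)-5,6-dimethyl-4-[(2-methyl-1,3-dioxolan-2-yl)methyl]cyclohex-3-ene-1,2-diol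
Product: 18 (4aR,5R,6R,7R)-6,7-dihydroxy-4a,5-dimethyl-5,6,7,8-tetrahydronaphthalen-2(4aH)-one, via keto aldehyde 16 (not isolated), via deconjugated enone 17 (not isolated)
Conditions: pyridinium p-toluenesulfonate (0.3 equiv), acetone/H2O (4:1), 40 °C; then KOH (0.5 M), MeOH, 0 °C → rt
Reagents that add atoms: water, O
Why: Buffered acid hydrolysis should free the C6 aldehyde and C8 ketone faster than the allylic alcohol ionises, and base then effects the intramolecular aldol condensation of the methyl ketone carbon C7 onto the non-enolisable aldehyde (six-membered ring B) and the conjugative shift of the C1=C10 alkene to C9=C10.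

Step 11
Reactants: 18 (4aR,5R,6R,7R)-6,7-dihydroxy-4a,5-dimethyl-5,6,7,8-tetrahydronaphthalen-2(4aH)-one
Product: 19 (4aR,5R,6R,7R)-7-[(tert-butyldimethylsilyl)oxy]-6-hydroxy-4a,5-dimethyl-5,6,7,8-tetrahydronaphthalen-2(4aH)-one
Conditions: TBSCl (1.2 equiv), imidazole, DMF, 0 °C
Reagents that add atoms: tert-butyldimethylsilyl chloride, CC(C)(C)[Si](C)(C)Cl
Why: Selective silylation should occur at O2 because the planar dienone locks ring A with the C5 methyl axial, so the axial C3 hydroxyl is screened by the syn-axial C5 methyl and the adjacent C4 methyl while the C2 hydroxyl is open.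

Step 12
Reactants: 20 (S)-2-methylbutan-1-ol
Product: 21 (S)-2-methylbutanal
Conditions: TEMPO (10 mol%), PhI(OAc)2 (1.1 equiv), CH2Cl2, rt; used as a solution
Reagents that add atoms: none
Why: Oxoammonium (TEMPO) oxidation under near-neutral conditions gives the aldehyde without over-oxidation and without epimerising the α-stereocentre.

Step 13
Reactants: 21 (S)-2-methylbutanal; 22 ethyl (2E)-4-(diethoxyphosphoryl)but-2-enoate (triethyl 4-phosphonocrotonate)
Product: 23 ethyl (2E,4E,6S)-6-methylocta-2,4-dienoate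
Conditions: 22, LiN(SiMe3)2 (1.1 equiv), THF, −78 °C; then 21, −78 → 0 °C
Reagents that add atoms: none
Why: Vinylogous Horner–Wadsworth–Emmons olefination with the preformed lithium phosphonate should form the new C4=C5 bond with E geometry and keep the E C2=C3 bond, and the low temperature protects the α-stereocentre of the aldehyde.

Step 14
Reactants: 23 ethyl (2E,4E,6S)-6-methylocta-2,4-dienoate
Product: 24 (2E,4E,6S)-6-methylocta-2,4-dienoic acid
Conditions: LiOH·H2O (3 equiv), THF/MeOH/H2O, rt; then 1 M HCl to pH 3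
Reagents that add atoms: lithium hydroxide, [Li+].[OH-]
Why: Saponification by acyl substitution does not touch the diene geometry or the remote stereocentre.

Step 15
Reactants: 19 (4aR,5R,6R,7R)-7-[(tert-butyldimethylsilyl)oxy]-6-hydroxy-4a,5-dimethyl-5,6,7,8-tetrahydronaphthalen-2(4aH)-one; 24 (2E,4E,6S)-6-methylocta-2,4-dienoic acid
Product: 26 (1R,2R,3R,8aR)-3-[(tert-butyldimethylsilyl)oxy]-1,8a-dimethyl-6-oxo-1,2,3,4,6,8a-hexahydronaphthalen-2-yl (2E,4E,6S)-6-methylocta-2,4-dienoate, via mixed anhydride 25 (not isolated)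
Conditions: 24 (2 equiv), 2,4,6-trichlorobenzoyl chloride (2 equiv), Et3N (3 equiv), toluene, rt; then 19, DMAP (2 equiv), 50 °C
Reagents that add atoms: none
Why: Yamaguchi esterification, in which DMAP attacks the less hindered dienoyl carbonyl of the mixed anhydride and the acylpyridinium acylates the hindered axial C3 hydroxyl with retention at C3, should not isomerise the dienoate.

Step 16
Reactants: 26 (1R,2R,3R,8aR)-3-[(tert-butyldimethylsilyl)oxy]-1,8a-dimethyl-6-oxo-1,2,3,4,6,8a-hexahydronaphthalen-2-yl (2E,4E,6S)-6-methylocta-2,4-dienoate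
Product: 27 the 6β,7β-epoxide of 26 (oxirane across C6–C7 on the face opposite the C5 methyl)
Conditions: t-BuOOH (3 equiv), DBU (1.2 equiv), CH2Cl2, 0 °C
Reagents that add atoms: tert-butyl hydroperoxide, CC(C)(C)OO
Why: Weitz–Scheffer nucleophilic epoxidation should occur at C6, the less substituted β-carbon of the cross-conjugated dienone, anti to the axial C5 methyl, leaving the C9=C10 bond and the much less electrophilic dienoate; both new stereocentres are removed in step 17.

Step 17
Reactants: 27 the 6β,7β-epoxide of 26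
Product: 28 (1R,2R,3R,8aS)-3-[(tert-butyldimethylsilyl)oxy]-7-hydroxy-1,8a-dimethyl-6-oxo-1,2,3,4,6,8a-hexahydronaphthalen-2-yl (2E,4E,6S)-6-methylocta-2,4-dienoate
Conditions: p-TsOH·H2O (0.3 equiv), toluene, 40 °C
Reagents that add atoms: none
Why: Acid-mediated isomerisation of an α,β-epoxy ketone to a diosphenol, by opening of the protonated epoxide at C6 and loss of the C7 proton, should give the enolised 1,2-diketone C6=C7(OH)–C8=O, as in the conversion of 1,2-epoxy-4-en-3-ones into 2-hydroxy-1,4-dien-3-ones.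

Step 18
Reactants: 28 (1R,2R,3R,8aS)-3-[(tert-butyldimethylsilyl)oxy]-7-hydroxy-1,8a-dimethyl-6-oxo-1,2,3,4,6,8a-hexahydronaphthalen-2-yl (2E,4E,6S)-6-methylocta-2,4-dienoate
Product: 29 Septeremophilane G, (1R,2R,3R,8aS)-3,7-dihydroxy-1,8a-dimethyl-6-oxo-1,2,3,4,6,8a-hexahydronaphthalen-2-yl (2E,4E,6S)-6-methylocta-2,4-dienoate
Conditions: HF·pyridine, THF/pyridine, 0 °C → rt
Reagents that add atoms: none
Why: Fluoride-mediated cleavage of the secondary silyl ether under buffered conditions should leave the dienoate, the diosphenol and the trans-diaxial hydroxy ester (which cannot undergo acyl migration) intact.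

**Compound list**

1 | ethyl 2-(2-methyl-1,3-dioxolan-2-yl)acetate | CCOC(=O)CC1(C)OCCO1 | starting material
2 | 2-(2-methyl-1,3-dioxolan-2-yl)acetaldehyde | O=CCC1(C)OCCO1 | intermediate
3 | 1-(triphenylphosphoranylidene)propan-2-one | CC(=O)C=P(c1ccccc1)(c1ccccc1)c1ccccc1 | starting material
4 | (3E)-5-(2-methyl-1,3-dioxolan-2-yl)pent-3-en-2-one | CC(=O)/C=C/CC1(C)OCCO1 | intermediate
5 | lithium (3E)-5-(2-methyl-1,3-dioxolan-2-yl)penta-1,3-dien-2-olate | [Li+].[O-]C(=C)/C=C/CC1(C)OCCO1 | intermediate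
6 | tert-butyldimethyl{[(3E)-5-(2-methyl-1,3-dioxolan-2-yl)penta-1,3-dien-2-yl]oxy}silane | C=C(O[Si](C)(C)C(C)(C)C)/C=C/CC1(C)OCCO1 | intermediate
7 | (2E)-2-methylbut-2-enal (tiglic aldehyde) | C/C=C(\C)C=O | starting material
8 | (1R,2S,6S)-4-[(tert-butyldimethylsilyl)oxy]-1,6-dimethyl-2-[(2-methyl-1,3-dioxolan-2-yl)methyl]cyclohex-3-ene-1-carbaldehyde | C1C(O[Si](C)(C)C(C)(C)C)=C[C@H](CC2(C)OCCO2)[C@](C)(C=O)[C@H]1C | intermediate
9 | (1R,6S)-1,6-dimethyl-2-[(2-methyl-1,3-dioxolan-2-yl)methyl]-4-oxocyclohex-2-ene-1-carbaldehyde | C1C(=O)C=C(CC2(C)OCCO2)[C@](C)(C=O)[C@H]1C | intermediate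
10 | (4R,5S)-4-(dimethoxymethyl)-4,5-dimethyl-3-[(2-methyl-1,3-dioxolan-2-yl)methyl]cyclohex-2-en-1-one | C1C(=O)C=C(CC2(C)OCCO2)[C@](C)(C(OC)OC)[C@H]1C | intermediate
11 | sodium dienolate of 10 (O–C2=C3, C1=C10) | C1=C([O-])C=C(CC2(C)OCCO2)[C@](C)(C(OC)OC)[C@H]1C.[Na+] | intermediate
12 | (4R,5R,6S)-4-(dimethoxymethyl)-6-hydroxy-4,5-dimethyl-3-[(2-methyl-1,3-dioxolan-2-yl)methyl]cyclohex-2-en-1-one | O=C1C=C(CC2(C)OCCO2)[C@](C)(C(OC)OC)[C@@H](C)[C@@H]1O | intermediate
13 | (1R,5R,6R)-5-(dimethoxymethyl)-5,6-dimethyl-4-[(2-methyl-1,3-dioxolan-2-yl)methyl]-2-oxocyclohex-3-en-1-yl chloroacetate | O=C1C=C(CC2(C)OCCO2)[C@](C)(C(OC)OC)[C@@H](C)[C@H]1OC(=O)CCl | intermediate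
14 | (4R,5R,6R)-4-(dimethoxymethyl)-6-hydroxy-4,5-dimethyl-3-[(2-methyl-1,3-dioxolan-2-yl)methyl]cyclohex-2-en-1-one | O=C1C=C(CC2(C)OCCO2)[C@](C)(C(OC)OC)[C@@H](C)[C@H]1O | intermediate
15 | (1R,2R,5R,6R)-5-(dimethoxymethyl)-5,6-dimethyl-4-[(2-methyl-1,3-dioxolan-2-yl)methyl]cyclohex-3-ene-1,2-diol | O[C@@H]1C=C(CC2(C)OCCO2)[C@](C)(C(OC)OC)[C@@H](C)[C@H]1O | intermediate
16 | (1R,4R,5R,6R)-4,5-dihydroxy-1,6-dimethyl-2-(2-oxopropyl)cyclohex-2-ene-1-carbaldehyde | O[C@@H]1C=C(CC(C)=O)[C@](C)(C=O)[C@@H](C)[C@H]1O | intermediate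
17 | (4aR,5R,6R,7R)-6,7-dihydroxy-4a,5-dimethyl-4a,5,6,7-tetrahydronaphthalen-2(1H)-one | O[C@@H]1C=C2CC(=O)C=C[C@]2(C)[C@@H](C)[C@H]1O | intermediate
18 | (4aR,5R,6R,7R)-6,7-dihydroxy-4a,5-dimethyl-5,6,7,8-tetrahydronaphthalen-2(4aH)-one | O[C@H]1[C@H](O)CC2=CC(=O)C=C[C@]2(C)[C@H]1C | intermediate
19 | (4aR,5R,6R,7R)-7-[(tert-butyldimethylsilyl)oxy]-6-hydroxy-4a,5-dimethyl-5,6,7,8-tetrahydronaphthalen-2(4aH)-one | O[C@H]1[C@H](O[Si](C)(C)C(C)(C)C)CC2=CC(=O)C=C[C@]2(C)[C@H]1C | intermediate
20 | (S)-2-methylbutan-1-ol | CC[C@H](C)CO | starting material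
21 | (S)-2-methylbutanal | CC[C@H](C)C=O | intermediate
22 | ethyl (2E)-4-(diethoxyphosphoryl)but-2-enoate | CCOC(=O)/C=C/CP(=O)(OCC)OCC | starting material
23 | ethyl (2E,4E,6S)-6-methylocta-2,4-dienoate | CC[C@H](C)/C=C/C=C/C(=O)OCC | intermediate
24 | (2E,4E,6S)-6-methylocta-2,4-dienoic acid | CC[C@H](C)/C=C/C=C/C(=O)O | intermediate
25 | (2E,4E,6S)-6-methylocta-2,4-dienoic 2,4,6-trichlorobenzoic anhydride | CC[C@H](C)/C=C/C=C/C(=O)OC(=O)c1c(Cl)cc(Cl)cc1Cl | intermediate
26 | (1R,2R,3R,8aR)-3-[(tert-butyldimethylsilyl)oxy]-1,8a-dimethyl-6-oxo-1,2,3,4,6,8a-hexahydronaphthalen-2-yl (2E,4E,6S)-6-methylocta-2,4-dienoate | CC[C@H](C)/C=C/C=C/C(=O)O[C@H]1[C@H](O[Si](C)(C)C(C)(C)C)CC2=CC(=O)C=C[C@]2(C)[C@H]1C | intermediate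
27 | 6β,7β-epoxide of 26 (oxirane on the face opposite the C5 methyl) | CC[C@H](C)/C=C/C=C/C(=O)O[C@H]1[C@H](O[Si](C)(C)C(C)(C)C)CC2=CC(=O)[C@@H]3O[C@@H]3[C@]2(C)[C@H]1C | intermediate
28 | (1R,2R,3R,8aS)-3-[(tert-butyldimethylsilyl)oxy]-7-hydroxy-1,8a-dimethyl-6-oxo-1,2,3,4,6,8a-hexahydronaphthalen-2-yl (2E,4E,6S)-6-methylocta-2,4-dienoate | CC[C@H](C)/C=C/C=C/C(=O)O[C@H]1[C@H](O[Si](C)(C)C(C)(C)C)CC2=CC(=O)C(O)=C[C@]2(C)[C@H]1C | intermediate
29 | Septeremophilane G | CC[C@H](C)/C=C/C=C/C(=O)O[C@H]1[C@H](O)CC2=CC(=O)C(O)=C[C@]2(C)[C@H]1C | target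

**Step count**

Total: 18 steps. Longest linear sequence: 15 steps (steps 1–11 and 15–18).

**Steps most likely to fail**

Step 8 (inversion at C3). The displacement has to come from the α face, cis to the C4 methyl and syn to the C5 methyl, so the oxyphosphonium may be lost by elimination or by acyl transfer with retention instead of being displaced with inversion. The fallback sets out from 10. The sodium dienolate 11 is brominated with N-bromosuccinimide (THF, −78 °C) instead of being hydroxylated, which should give the 3β-bromo enone F1 by attack anti to the methyl groups. This α-bromo ketone is a faster SN2 substrate with a small leaving group; HCO2Cs in DMF at 0 °C should displace it to the inverted 3α-formate F2. Methanolysis (NaHCO3, MeOH) comes back to the route at 14.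

Step 17 (epoxy ketone to diosphenol). Under acid the opened epoxide may react by migration of a C5 substituent or of the acyl carbon (ring contraction) instead of simple proton loss, and the silyl ether may be lost early. The fallback sets out from 19 and forms the diosphenol before the ester is attached. Alkaline hydrogen peroxide (H2O2, NaOH, MeOH, 0 °C) should give the epoxy alcohol F3. Aqueous KOH in tert-butanol at 40 °C should then open it by hydroxide attack at C7 and β-elimination of the C6 hydroxyl to the diosphenol alcohol F4. TBSCl and imidazole should silylate the acidic enol hydroxyl but not the hindered C3 hydroxyl, giving the bis-silyl ether F5. Esterification with 24 through 25 as in step 15 gives the bis-silyl ester F6, and HF·pyridine removes both silyl groups to come back to the route at 29.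

Step 4 (key cycloaddition). Facial selectivity may be insufficient, or the strongly acidic catalyst may protodesilylate the diene before cycloaddition. The fallback sets out from 6 and 7 and replaces catalyst control by resolution. Me2AlCl (1 equiv, CH2Cl2, −78 °C) should promote the same cycloaddition and give 8 together with its enantiomer F7. Saegusa–Ito oxidation as in step 5 gives 9 together with its enantiomer F8. Condensation of this racemic aldehyde with (1R,2R)-N,N′-dimethyl-1,2-diphenylethane-1,2-diamine (Et2O, molecular sieves) gives the diastereomeric imidazolidines F9 (from 9) and F10 (from F8), which are separated by chromatography. Hydrolysis of F9 on wet silica gel comes back to the route at 9.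

**Further compounds**

F1 | step 8 | (4R,5R,6S)-6-bromo-4-(dimethoxymethyl)-4,5-dimethyl-3-[(2-methyl-1,3-dioxolan-2-yl)methyl]cyclohex-2-en-1-one | O=C1C=C(CC2(C)OCCO2)[C@](C)(C(OC)OC)[C@@H](C)[C@@H]1Br
F2 | step 8 | (1R,5R,6R)-5-(dimethoxymethyl)-5,6-dimethyl-4-[(2-methyl-1,3-dioxolan-2-yl)methyl]-2-oxocyclohex-3-en-1-yl formate | O=C1C=C(CC2(C)OCCO2)[C@](C)(C(OC)OC)[C@@H](C)[C@H]1OC=O
F3 | step 17 | 6β,7β-epoxide of 19 | O[C@H]1[C@H](O[Si](C)(C)C(C)(C)C)CC2=CC(=O)[C@@H]3O[C@@H]3[C@]2(C)[C@H]1C
F4 | step 17 | (4aS,5R,6R,7R)-7-[(tert-butyldimethylsilyl)oxy]-3,6-dihydroxy-4a,5-dimethyl-5,6,7,8-tetrahydronaphthalen-2(4aH)-one | O[C@H]1[C@H](O[Si](C)(C)C(C)(C)C)CC2=CC(=O)C(O)=C[C@]2(C)[C@H]1C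
F5 | step 17 | (4aS,5R,6R,7R)-3,7-bis[(tert-butyldimethylsilyl)oxy]-6-hydroxy-4a,5-dimethyl-5,6,7,8-tetrahydronaphthalen-2(4aH)-one | O[C@H]1[C@H](O[Si](C)(C)C(C)(C)C)CC2=CC(=O)C(O[Si](C)(C)C(C)(C)C)=C[C@]2(C)[C@H]1C
F6 | step 17 | (1R,2R,3R,8aS)-3,7-bis[(tert-butyldimethylsilyl)oxy]-1,8a-dimethyl-6-oxo-1,2,3,4,6,8a-hexahydronaphthalen-2-yl (2E,4E,6S)-6-methylocta-2,4-dienoate | CC[C@H](C)/C=C/C=C/C(=O)O[C@H]1[C@H](O[Si](C)(C)C(C)(C)C)CC2=CC(=O)C(O[Si](C)(C)C(C)(C)C)=C[C@]2(C)[C@H]1C
F7 | step 4 | enantiomer of 8, (1S,2R,6R)-4-[(tert-butyldimethylsilyl)oxy]-1,6-dimethyl-2-[(2-methyl-1,3-dioxolan-2-yl)methyl]cyclohex-3-ene-1-carbaldehyde | C1C(O[Si](C)(C)C(C)(C)C)=C[C@@H](CC2(C)OCCO2)[C@@](C)(C=O)[C@@H]1C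
F8 | step 4 | enantiomer of 9, (1S,6R)-1,6-dimethyl-2-[(2-methyl-1,3-dioxolan-2-yl)methyl]-4-oxocyclohex-2-ene-1-carbaldehyde | C1C(=O)C=C(CC2(C)OCCO2)[C@@](C)(C=O)[C@@H]1C
F9 | step 4 | imidazolidine of 9 with (1R,2R)-N,N′-dimethyl-1,2-diphenylethane-1,2-diamine | C1C(=O)C=C(CC2(C)OCCO2)[C@](C)(C3N(C)[C@H](c4ccccc4)[C@@H](c4ccccc4)N3C)[C@H]1C
F10 | step 4 | imidazolidine of F8 with (1R,2R)-N,N′-dimethyl-1,2-diphenylethane-1,2-diamine | C1C(=O)C=C(CC2(C)OCCO2)[C@@](C)(C3N(C)[C@H](c4ccccc4)[C@@H](c4ccccc4)N3C)[C@@H]1C
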